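**Strategy.** Everything rests on cutting ring D, the para-phenylene ring, across its C2–C3 and C4–C5 bonds, which turns it into a 4-aryloxy-2-pyranone on the oxygen of catechol ring C and a terminal ynone on the side chain of methoxy ring A. In one thermal operation the pyranone adds to the alkyne and expels carbon dioxide, so that ring D appears with its ether oxygen (C1) para to the ketone-level bridge carbon on C4 while the 18-membered ring closes. The precursor is the open-chain ynone 16, in which rings A, B (meta-phenylene) and C are already joined by one diaryl ether and one ethylene bridge and ring C carries a benzyl ether and the pyranonyl ether.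

Key step: step 12

Remarks on the chemistry:
- Ring A is the methoxy-bearing 1,2,3-trisubstituted ring, ring B the meta-phenylene ring, ring C the ring with the (benzylated) hydroxyl, ring D the para-phenylene ring made in step 12.
- The target has no stereocentre. The THP acetal carbon (2, 6, 7, 9, 10) and the carbinol carbons (12, 15, 20) are racemic and are all removed on the way.
- The pyranone is brought in as its 4-bromide, not as a 4-sulfonate, because a phenoxide can attack sulfur of an enol sulfonate and only transfer the sulfonyl group.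
- The stilbene is reduced over sulfide-poisoned palladium so that the aryl benzyl ether survives.
- The ring C 3-hydroxyl is masked as a THP acetal so that only the ring B phenol is free for the fluoride displacement; the acetal falls off in the same acid step that unmasks the homologated aldehyde.

**Route**

Step 1
Reactants: 1 4-(benzyloxy)-3-hydroxybenzaldehyde
Product: 2 4-(benzyloxy)-3-(tetrahydro-2H-pyran-2-yloxy)benzaldehyde (racemic)
Conditions: DHP, PPTS (cat.), CH2Cl2, rt
Reagents that add atoms: 3,4-dihydro-2H-pyran, C1CCOC=C1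
Why: Acid-catalysed addition of the phenol to the enol ether (THP acetal formation) masks the ring C 3-hydroxyl with a group that tolerates ylides, carbonate and hydrogenation.

Step 2
Reactants: 3 3-(hydroxymethyl)phenol
Product: 4 (3-hydroxybenzyl)triphenylphosphonium bromide
Conditions: Ph3P·HBr, MeCN, reflux
Reagents that add atoms: triphenylphosphine hydrobromide, Br.c1ccc(cc1)P(c1ccccc1)c1ccccc1
Why: Phosphonium salt formation from a benzylic alcohol: the alcohol is activated by HBr and captured by triphenylphosphine, while the phenol does not react.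

Step 3
Reactants: 4 (3-hydroxybenzyl)triphenylphosphonium bromide; 2 4-(benzyloxy)-3-(tetrahydro-2H-pyran-2-yloxy)benzaldehyde
Product: 6 3-{2-[4-(benzyloxy)-3-(tetrahydro-2H-pyran-2-yloxy)phenyl]ethenyl}phenol (E/Z mixture), via phenolate ylide 5 (not isolated)
Conditions: KOtBu (2.2 equiv), THF, 0 °C; then 2, rt; aq. NH4Cl
Reagents that add atoms: none
Why: Wittig olefination in which two equivalents of base give a phenolate ylide that cannot collapse to a quinone methide (oxygen meta to the ylide carbon) and condenses with the aldehyde; the alkene geometry is irrelevant because it is reduced next.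

Step 4
Reactants: 6 3-{2-[4-(benzyloxy)-3-(tetrahydro-2H-pyran-2-yloxy)phenyl]ethenyl}phenol
Product: 7 3-{2-[4-(benzyloxy)-3-(tetrahydro-2H-pyran-2-yloxy)phenyl]ethyl}phenol (racemic)
Conditions: H2 (1 atm), 10% Pd/C, Ph2S (0.01 equiv), EtOAc, rt
Reagents that add atoms: none
Why: Catalytic hydrogenation over sulfide-poisoned palladium on carbon should saturate the stilbene double bond while the poison suppresses hydrogenolysis of the aryl benzyl ether, and the neutral medium leaves the THP acetal intact.

Step 5
Reactants: 7 3-{2-[4-(benzyloxy)-3-(tetrahydro-2H-pyran-2-yloxy)phenyl]ethyl}phenol; 8 2-fluoro-3-methoxybenzaldehyde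
Product: 9 2-(3-{2-[4-(benzyloxy)-3-(tetrahydro-2H-pyran-2-yloxy)phenyl]ethyl}phenoxy)-3-methoxybenzaldehyde (racemic)
Conditions: K2CO3, DMF, 100 °C
Reagents that add atoms: none
Why: Nucleophilic aromatic substitution (addition–elimination) in which the ortho-formyl group activates the fluoride toward the ring B phenoxide, the only free phenol in 7.

Step 6
Reactants: 9 2-(3-{2-[4-(benzyloxy)-3-(tetrahydro-2H-pyran-2-yloxy)phenyl]ethyl}phenoxy)-3-methoxybenzaldehyde
Product: 10 2-[2-(benzyloxy)-5-(2-{3-[2-methoxy-6-(2-methoxyethenyl)phenoxy]phenyl}ethyl)phenoxy]tetrahydro-2H-pyran (E/Z mixture)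
Conditions: MeOCH2PPh3Cl, KOtBu, THF, 0 °C to rt
Reagents that add atoms: (methoxymethyl)triphenylphosphonium chloride, [Cl-].COC[P+](c1ccccc1)(c1ccccc1)c1ccccc1
Why: Wittig olefination of a non-enolisable aryl aldehyde with the methoxymethylene ylide gives the one-carbon-homologated enol ether, whose geometry does not matter.

Step 7
Reactants: 10 2-[2-(benzyloxy)-5-(2-{3-[2-methoxy-6-(2-methoxyethenyl)phenoxy]phenyl}ethyl)phenoxy]tetrahydro-2H-pyran
Product: 11 2-[2-(3-{2-[4-(benzyloxy)-3-hydroxyphenyl]ethyl}phenoxy)-3-methoxyphenyl]acetaldehyde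
Conditions: 1 M HCl, THF, 40 °C; crude product used at once
Reagents that add atoms: water, O
Why: Dilute aqueous acid hydrolyses the enol ether to the arylacetaldehyde and, in the same pot, the aryl THP acetal to the phenol (acetal hydrolysis), conditions too mild for Friedel–Crafts closure onto ring B.

Step 8
Reactants: 11 2-[2-(3-{2-[4-(benzyloxy)-3-hydroxyphenyl]ethyl}phenoxy)-3-methoxyphenyl]acetaldehyde
Product: 12 1-[2-(3-{2-[4-(benzyloxy)-3-hydroxyphenyl]ethyl}phenoxy)-3-methoxyphenyl]but-3-yn-2-ol (racemic)
Conditions: HC≡CMgBr (3.5 equiv), THF, −20 to 0 °C; aq. NH4Cl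
Reagents that add atoms: ethynylmagnesium bromide, C#C[Mg]Br
Why: Grignard 1,2-addition in which the first equivalent deprotonates the phenol and further reagent adds to the aldehyde at low temperature; the new carbinol centre is racemic and is erased by the oxidation in step 11.

Step 9
Reactants: 13 4-hydroxy-2H-pyran-2-one
Product: 14 4-bromo-2H-pyran-2-one
Conditions: Bu4NBr, P2O5, toluene, 100 °C
Reagents that add atoms: tetrabutylammonium bromide, [Br-].CCCC[N+](CCCC)(CCCC)CCCC
Why: Dehydroxy-bromination of a vinylogous acid: phosphorylation of the 4-hydroxyl followed by addition–elimination of bromide, as is routine for 4-hydroxy-6-methyl-2-pyranone and 4-hydroxycoumarins.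

Step 10
Reactants: 12 1-[2-(3-{2-[4-(benzyloxy)-3-hydroxyphenyl]ethyl}phenoxy)-3-methoxyphenyl]but-3-yn-2-ol; 14 4-bromo-2H-pyran-2-one
Product: 15 4-[2-(benzyloxy)-5-(2-{3-[2-(2-hydroxybut-3-yn-1-yl)-6-methoxyphenoxy]phenyl}ethyl)phenoxy]-2H-pyran-2-one (racemic)
Conditions: K2CO3, MeCN, rt to 40 °C
Reagents that add atoms: none
Why: Nucleophilic vinylic substitution (conjugate addition–elimination at C4 of the vinylogous acyl bromide) by the phenoxide, the only site that carbonate deprotonates, so the secondary alcohol and the alkyne C–H are left alone.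

Step 11
Reactants: 15 4-[2-(benzyloxy)-5-(2-{3-[2-(2-hydroxybut-3-yn-1-yl)-6-methoxyphenoxy]phenyl}ethyl)phenoxy]-2H-pyran-2-one
Product: 16 4-[2-(benzyloxy)-5-(2-{3-[2-methoxy-6-(2-oxobut-3-yn-1-yl)phenoxy]phenyl}ethyl)phenoxy]-2H-pyran-2-one
Conditions: Dess–Martin periodinane, CH2Cl2, 0 °C to rt; used directly
Reagents that add atoms: none
Why: Dess–Martin oxidation of the secondary propargylic alcohol gives the terminal ynone under near-neutral conditions that spare the pyranone and the benzyl ether; it comes last so that no free phenol ever meets the ynone.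

Step 12
Reactants: 16 4-[2-(benzyloxy)-5-(2-{3-[2-methoxy-6-(2-oxobut-3-yn-1-yl)phenoxy]phenyl}ethyl)phenoxy]-2H-pyran-2-one
Product: 18 benzyl-protected 18-membered macrocyclic aryl ketone (ring D formed; carbonyl on the ring D side of the ring A–ring D bridge), via bridged lactone adduct 17 (not isolated)
Conditions: 1,2-dichlorobenzene (1 mM, syringe-pump addition), BHT (cat.), 150 °C
Reagents that add atoms: none
Why: On heating, the diene of the 4-aryloxy-2-pyranone (C3 to C6) adds across the ynone triple bond in an intramolecular [4+2] cycloaddition, joining pyranone C3 to the terminal alkyne carbon and C6 to the acyl-bearing carbon, and the 2-oxabicyclo[2.2.2]octadienone 17 then ejects carbon dioxide by retro-[4+2] to aromatise as ring D. The closest known reaction type is the 2-pyranone–alkyne Diels–Alder/decarboxylation sequence, which has been run intramolecularly to close cyclophanes. Ring D closes by the cycloaddition (four pyranone carbons plus two alkyne carbons) followed by cycloreversion, and the 18-membered ring closes in the same bond-forming event as a macrocyclisation across the tether, because pyranone C4 (through its ether oxygen) and the alkyne (through its carbonyl) sit at the two ends of the ring C–ring B–ring A chain. No stereocentre remains in 18, since the two bridgehead centres of 17 vanish when carbon dioxide leaves. The step needs the ether oxygen and the acyl group para on ring D and ring closure in preference to oligomerisation: the first should follow from pairing the most nucleophilic diene terminus (C3, the β-carbon of the enol ether) with the electrophilic terminal carbon of the ynone, the second from slow addition into hot solvent at millimolar concentration, where the long flexible tether puts no strain on the para-bridged ring.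

Step 13
Reactants: 18 benzyl-protected 18-membered macrocyclic aryl ketone
Product: 21 CNP0309263.0 (18-membered macrocyclic bis(bibenzyl) with one methoxy group on ring A and one free hydroxyl on ring C), via debenzylated phenol ketone 19 (not isolated), via benzylic alcohol 20 (not isolated)
Conditions: H2 (4 atm), 10% Pd/C, AcOH/EtOAc, H2SO4 (cat.), 50 °C
Reagents that add atoms: none
Why: Catalytic hydrogenation and hydrogenolysis: the benzyl ether is cleaved, the aryl ketone is reduced to the benzylic alcohol, and acid together with the para-aryloxy group promotes hydrogenolysis of that benzylic C–O bond to the methylene, while the diaryl ethers and the methyl ether are inert.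

**Compound list**

1 | 4-(benzyloxy)-3-hydroxybenzaldehyde | O=Cc1ccc(OCc2ccccc2)c(O)c1 | starting material
2 | 4-(benzyloxy)-3-(tetrahydro-2H-pyran-2-yloxy)benzaldehyde (racemic) | O=Cc1ccc(OCc2ccccc2)c(OC2CCCCO2)c1 | intermediate
3 | 3-(hydroxymethyl)phenol | OCc1cccc(O)c1 | starting material
4 | (3-hydroxybenzyl)triphenylphosphonium bromide | [Br-].Oc1cccc(C[P+](c2ccccc2)(c2ccccc2)c2ccccc2)c1 | intermediate
5 | potassium 3-[(triphenylphosphoranylidene)methyl]phenolate (phenolate ylide, not isolated) | [K+].[O-]c1cccc(C=P(c2ccccc2)(c2ccccc2)c2ccccc2)c1 | intermediate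
6 | 3-{2-[4-(benzyloxy)-3-(tetrahydro-2H-pyran-2-yloxy)phenyl]ethenyl}phenol (E/Z mixture, racemic) | Oc1cccc(C=Cc2ccc(OCc3ccccc3)c(OC3CCCCO3)c2)c1 | intermediate
7 | 3-{2-[4-(benzyloxy)-3-(tetrahydro-2H-pyran-2-yloxy)phenyl]ethyl}phenol (racemic) | Oc1cccc(CCc2ccc(OCc3ccccc3)c(OC3CCCCO3)c2)c1 | intermediate
8 | 2-fluoro-3-methoxybenzaldehyde | COc1cccc(C=O)c1F | starting material
9 | 2-(3-{2-[4-(benzyloxy)-3-(tetrahydro-2H-pyran-2-yloxy)phenyl]ethyl}phenoxy)-3-methoxybenzaldehyde (racemic) | COc1cccc(C=O)c1Oc1cccc(CCc2ccc(OCc3ccccc3)c(OC3CCCCO3)c2)c1 | intermediate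
10 | 2-[2-(benzyloxy)-5-(2-{3-[2-methoxy-6-(2-methoxyethenyl)phenoxy]phenyl}ethyl)phenoxy]tetrahydro-2H-pyran (E/Z mixture, racemic) | COC=Cc1cccc(OC)c1Oc1cccc(CCc2ccc(OCc3ccccc3)c(OC3CCCCO3)c2)c1 | intermediate
11 | 2-[2-(3-{2-[4-(benzyloxy)-3-hydroxyphenyl]ethyl}phenoxy)-3-methoxyphenyl]acetaldehyde | COc1cccc(CC=O)c1Oc1cccc(CCc2ccc(OCc3ccccc3)c(O)c2)c1 | intermediate
12 | 1-[2-(3-{2-[4-(benzyloxy)-3-hydroxyphenyl]ethyl}phenoxy)-3-methoxyphenyl]but-3-yn-2-ol (racemic) | COc1cccc(CC(O)C#C)c1Oc1cccc(CCc2ccc(OCc3ccccc3)c(O)c2)c1 | intermediate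
13 | 4-hydroxy-2H-pyran-2-one | O=c1cc(O)cco1 | starting material
14 | 4-bromo-2H-pyran-2-one | O=c1cc(Br)cco1 | intermediate
15 | 4-[2-(benzyloxy)-5-(2-{3-[2-(2-hydroxybut-3-yn-1-yl)-6-methoxyphenoxy]phenyl}ethyl)phenoxy]-2H-pyran-2-one (racemic) | COc1cccc(CC(O)C#C)c1Oc1cccc(CCc2ccc(OCc3ccccc3)c(Oc3ccoc(=O)c3)c2)c1 | intermediate
16 | 4-[2-(benzyloxy)-5-(2-{3-[2-methoxy-6-(2-oxobut-3-yn-1-yl)phenoxy]phenyl}ethyl)phenoxy]-2H-pyran-2-one (seco ynone, key-step precursor) | COc1cccc(CC(=O)C#C)c1Oc1cccc(CCc2ccc(OCc3ccccc3)c(Oc3ccoc(=O)c3)c2)c1 | intermediate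
17 | bridged lactone adduct: macrocycle in which ring D is still a 2-oxabicyclo[2.2.2]octa-5,7-dien-3-one, with the ring C oxygen on C5 and the ketone carbonyl on C7 (racemic, not isolated) | COc1cccc2c1Oc1cccc(c1)CCc1ccc(OCc3ccccc3)c(c1)OC1=CC3OC(=O)C1C=C3C(=O)C2 | intermediate
18 | benzyl-protected 18-membered macrocyclic aryl ketone (key-step product) | COc1cccc2c1Oc1cccc(c1)CCc1ccc(OCc3ccccc3)c(c1)Oc1ccc(cc1)C(=O)C2 | intermediate
19 | debenzylated macrocyclic phenol ketone (not isolated) | COc1cccc2c1Oc1cccc(c1)CCc1ccc(O)c(c1)Oc1ccc(cc1)C(=O)C2 | intermediate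
20 | macrocyclic benzylic alcohol (racemic, not isolated) | COc1cccc2c1Oc1cccc(c1)CCc1ccc(O)c(c1)Oc1ccc(cc1)C(O)C2 | intermediate
21 | CNP0309263.0 | COc1cccc2c1Oc1cccc(c1)CCc1ccc(O)c(c1)Oc1ccc(cc1)CC2 | target

**Step count.** Total: 13 steps. Longest linear sequence: 11 steps (1, 3, 4, 5, 6, 7, 8, 10, 11, 12, 13 from compound 1).

**Steps most likely to fail**

1. Step 12. At the temperature needed, intermolecular cycloaddition (oligomer formation) or thermal decay of the terminal ynone may outrun ring closure, or the diene may add in the opposite orientation and give the meta-bridged 17-membered isomer. The fallback sets out from 9 and rejoins the route at 21; it closes the macrocycle at the ring A–ring D ethylene bridge by reductive carbonyl coupling. The THP group of 9 is removed (PPTS, EtOH, 50 °C) to give 2-(3-{2-[4-(benzyloxy)-3-hydroxyphenyl]ethyl}phenoxy)-3-methoxybenzaldehyde F1. Its phenol displaces fluoride from 4-fluorobenzaldehyde (K2CO3, DMF, 130 °C) to give the dialdehyde 2-(3-{2-[4-(benzyloxy)-3-(4-formylphenoxy)phenyl]ethyl}phenoxy)-3-methoxybenzaldehyde F2. Intramolecular McMurry coupling (TiCl4, Zn, pyridine, THF, reflux, high dilution) should give the macrocyclic stilbene benzyl ether F3 as an E/Z mixture. Hydrogenation (H2, 10% Pd/C, EtOAc/MeOH) then saturates the alkene and removes the benzyl group to give 21.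

2. Step 8. The Grignard reagent may act as a base on the enolisable arylacetaldehyde 11 (enolate formation, aldol condensation), and 11 may degrade before it is used. The fallback sets out from 9 and rejoins the route at 12; it inverts the polarity so that the benzylic carbon is the nucleophile. Reduction of 9 (NaBH4, MeOH, 0 °C) gives the benzylic alcohol F4. Appel-type chlorination (PPh3, N-chlorosuccinimide, THF, 0 °C) gives the benzylic chloride F5. Zinc insertion (Zn dust, LiCl, THF, rt) gives the benzylic zinc chloride F6, used in solution, which adds to 3-(trimethylsilyl)propynal (0 °C to rt) to give the silylated propargylic alcohol F7. K2CO3 in MeOH removes the alkynyl silyl group to give the THP-protected terminal alkyne F8, and PPTS in MeOH then removes the THP group to give 12.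

3. Step 3. The doubly deprotonated phenolate ylide may be poorly soluble and sluggish, so that the aldehyde is consumed incompletely. The fallback sets out from 2 and rejoins the route at 7; it joins rings C and B through an alkyne. Homologation of 2 with the Ohira–Bestmann reagent (dimethyl (1-diazo-2-oxopropyl)phosphonate, K2CO3, MeOH, rt) gives the aryl alkyne 1-(benzyloxy)-4-ethynyl-2-(tetrahydro-2H-pyran-2-yloxy)benzene F9. Sonogashira coupling with 3-iodophenol (PdCl2(PPh3)2, CuI, Et3N, THF, rt) gives the diarylalkyne 3-{[4-(benzyloxy)-3-(tetrahydro-2H-pyran-2-yloxy)phenyl]ethynyl}phenol F10. Hydrogenation under the conditions of step 4 (H2, 10% Pd/C, Ph2S, EtOAc) reduces the triple bond to the ethylene bridge and gives 7.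

**Further compounds**

F1 | step 12 | 2-(3-{2-[4-(benzyloxy)-3-hydroxyphenyl]ethyl}phenoxy)-3-methoxybenzaldehyde | COc1cccc(C=O)c1Oc1cccc(CCc2ccc(OCc3ccccc3)c(O)c2)c1
F2 | step 12 | 2-(3-{2-[4-(benzyloxy)-3-(4-formylphenoxy)phenyl]ethyl}phenoxy)-3-methoxybenzaldehyde | COc1cccc(C=O)c1Oc1cccc(CCc2ccc(OCc3ccccc3)c(Oc3ccc(C=O)cc3)c2)c1
F3 | step 12 | macrocyclic stilbene benzyl ether (E/Z mixture) | COc1cccc2c1Oc1cccc(c1)CCc1ccc(OCc3ccccc3)c(c1)Oc1ccc(cc1)C=C2
F4 | step 8 | [2-(3-{2-[4-(benzyloxy)-3-(tetrahydro-2H-pyran-2-yloxy)phenyl]ethyl}phenoxy)-3-methoxyphenyl]methanol (racemic) | COc1cccc(CO)c1Oc1cccc(CCc2ccc(OCc3ccccc3)c(OC3CCCCO3)c2)c1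
F5 | step 8 | 2-[2-(benzyloxy)-5-(2-{3-[2-(chloromethyl)-6-methoxyphenoxy]phenyl}ethyl)phenoxy]tetrahydro-2H-pyran (racemic) | COc1cccc(CCl)c1Oc1cccc(CCc2ccc(OCc3ccccc3)c(OC3CCCCO3)c2)c1
F6 | step 8 | benzylic zinc chloride derived from F5 (in solution) | COc1cccc(C[Zn]Cl)c1Oc1cccc(CCc2ccc(OCc3ccccc3)c(OC3CCCCO3)c2)c1
F7 | step 8 | 1-[2-(3-{2-[4-(benzyloxy)-3-(tetrahydro-2H-pyran-2-yloxy)phenyl]ethyl}phenoxy)-3-methoxyphenyl]-4-(trimethylsilyl)but-3-yn-2-ol (diastereomer mixture) | COc1cccc(CC(O)C#C[Si](C)(C)C)c1Oc1cccc(CCc2ccc(OCc3ccccc3)c(OC3CCCCO3)c2)c1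
F8 | step 8 | 1-[2-(3-{2-[4-(benzyloxy)-3-(tetrahydro-2H-pyran-2-yloxy)phenyl]ethyl}phenoxy)-3-methoxyphenyl]but-3-yn-2-ol (diastereomer mixture) | COc1cccc(CC(O)C#C)c1Oc1cccc(CCc2ccc(OCc3ccccc3)c(OC3CCCCO3)c2)c1
F9 | step 3 | 1-(benzyloxy)-4-ethynyl-2-(tetrahydro-2H-pyran-2-yloxy)benzene (racemic) | C#Cc1ccc(OCc2ccccc2)c(OC2CCCCO2)c1
F10 | step 3 | 3-{[4-(benzyloxy)-3-(tetrahydro-2H-pyran-2-yloxy)phenyl]ethynyl}phenol (racemic) | Oc1cccc(C#Cc2ccc(OCc3ccccc3)c(OC3CCCCO3)c2)c1
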